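**Assumption:** the SMILES carries no stereodescriptor, and the molecule has no stereocentre and no configurationally stable axis (each biaryl axis bears a symmetric 2,4,6-trioxygenated ring). The target is therefore achiral and no stereocontrol is needed.

**Ring labels:** C = central ring; E = chlorinated ring; B and D = the two tetra-oxygenated arm rings; A and F = the terminal O-linked trihydroxyphenyl rings; G and H = the C-linked trihydroxyphenyl rings. The molecule has a mirror plane through rings C and E, and the route exploits it in both directions at once.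

## Retrosynthetic overview

1. Target 17 ⇐ nonadeca-O-methyl ether 16 by global demethylation. No benzene ring is built de novo: all eight are bought and joined.
2. 16 ⇐ bis-phenol 14 + 2 × 2-iodo-1,3,5-trimethoxybenzene (two-fold Ullmann, rings A and F); 14 ⇐ bis-aldehyde 12 by two-fold Dakin oxidation.
3. 12 ⇐ hindered phenol 8 + ring E boronic acid 11 (Chan–Lam at the central oxygen of ring C; 11 by C–H borylation).
4. Key step: 8 ⇐ 2,6-dichloro-1,4-benzoquinone + 2 × phenol 4. A double addition–elimination makes both C–O–B/D ether bonds at once, and the quinone carbonyls become O-1 and O-4 of ring C.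
5. 4 ⇐ syringaldehyde by bromination and Suzuki coupling. Order of joining: B/D with G/H → C → E → A/F.

## Route

Step 1
Reactants: 1 syringaldehyde (4-hydroxy-3,5-dimethoxybenzaldehyde)
Product: 2 2-bromo-4-hydroxy-3,5-dimethoxybenzaldehyde
Conditions: Br2 (1.05 equiv), NaOAc (1.1 equiv), AcOH, rt, 3 h
Reagents that add atoms: bromine, BrBr
Why: Electrophilic aromatic bromination, in which the only free positions (C2 and C6, equivalent) are ortho to one methoxy group and para to the other, so a single monobromide forms and is deactivated toward a second bromination.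

Step 2
Reactants: 2 2-bromo-4-hydroxy-3,5-dimethoxybenzaldehyde; 3 (2,4,6-trimethoxyphenyl)boronic acid (1.8 equiv)
Product: 4 4-hydroxy-3,5-dimethoxy-2-(2,4,6-trimethoxyphenyl)benzaldehyde
Conditions: Pd(OAc)2 (5 mol%), SPhos (10 mol%), K3PO4 (4 equiv), toluene/H2O 10:1, 90 °C, 16 h
Reagents that add atoms: none
Why: Suzuki–Miyaura coupling, for which SPhos-ligated zerovalent palladium is the established system for tetra-ortho-substituted alkoxy biaryls, with the ortho-formyl group speeding oxidative addition and excess boronic acid offsetting protodeboronation.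

Step 3 (key step)
Reactants: 4 4-hydroxy-3,5-dimethoxy-2-(2,4,6-trimethoxyphenyl)benzaldehyde (2.1 equiv); 5 2,6-dichloro-1,4-benzoquinone (1.0 equiv)
Product: 7 2,6-bis[4-formyl-2,6-dimethoxy-3-(2,4,6-trimethoxyphenyl)phenoxy]benzene-1,4-diol, via bis(aryloxy)benzoquinone 6 (not isolated)
Conditions: Cs2CO3 (2.2 equiv), MeCN, 0 °C to rt, 6 h; then aq. Na2S2O4, EtOAc, rt, 15 min
Reagents that add atoms: none
Why: Two-directional vinylogous addition–elimination (substitution of a β-chloro enone, the known route to aryloxyquinones) by a phenoxide whose ortho and para carbons are all blocked and whose para-formyl group tames it against electron transfer, followed by dithionite reduction of the quinone to the hydroquinone.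

Step 4
Reactants: 7 2,6-bis[4-formyl-2,6-dimethoxy-3-(2,4,6-trimethoxyphenyl)phenoxy]benzene-1,4-diol
Product: 8 2,6-bis[4-formyl-2,6-dimethoxy-3-(2,4,6-trimethoxyphenyl)phenoxy]-4-methoxyphenol
Conditions: MeI (1.05 equiv), K2CO3 (1.1 equiv), degassed acetone, rt, Ar, 12 h
Reagents that add atoms: iodomethane, CI
Why: Williamson etherification that is selective because the 4-OH is both the more acidic hydroxyl (two meta aryloxy groups) and unhindered, whereas the 1-OH lies between two bulky aryloxy groups.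

Step 5
Reactants: 9 2-chloro-1,3-dimethoxybenzene
Product: 11 (4-chloro-3,5-dimethoxyphenyl)boronic acid, via aryl pinacol boronate 10 (not isolated)
Conditions: [Ir(OMe)(cod)]2 (1.5 mol%), 4,4'-di-tert-butyl-2,2'-bipyridine (3 mol%), B2pin2 (1.0 equiv), THF, 80 °C, 16 h; then NaIO4 (3 equiv), THF/H2O, 1 M HCl, rt, 4 h
Reagents that add atoms: bis(pinacolato)diboron, CC1(C)OB(OC1(C)C)B1OC(C)(C)C(C)(C)O1; water, O
Why: Sterically controlled iridium-catalysed C–H borylation reacts only at C5, the one C–H with no ortho substituent, and periodate cleavage of the pinacol ester (oxidative hydrolysis) gives the free boronic acid needed for the next coupling.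

Step 6
Reactants: 8 2,6-bis[4-formyl-2,6-dimethoxy-3-(2,4,6-trimethoxyphenyl)phenoxy]-4-methoxyphenol; 11 (4-chloro-3,5-dimethoxyphenyl)boronic acid (3 equiv)
Product: 12 2-(4-chloro-3,5-dimethoxyphenoxy)-1,3-bis[4-formyl-2,6-dimethoxy-3-(2,4,6-trimethoxyphenyl)phenoxy]-5-methoxybenzene
Conditions: Cu(OAc)2 (1.5 equiv, reoxidised by O2), pyridine (5 equiv), 4 Å MS, CH2Cl2, O2 balloon, rt, 48 h
Reagents that add atoms: none
Why: Chan–Lam oxidative O-arylation at room temperature, precedented for 2,6-disubstituted phenols, using an unhindered boronic acid and leaving the aryl chloride and aldehydes untouched.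

Step 7
Reactants: 12 2-(4-chloro-3,5-dimethoxyphenoxy)-1,3-bis[4-formyl-2,6-dimethoxy-3-(2,4,6-trimethoxyphenyl)phenoxy]-5-methoxybenzene
Product: 14 2-(4-chloro-3,5-dimethoxyphenoxy)-1,3-bis[4-hydroxy-2,6-dimethoxy-3-(2,4,6-trimethoxyphenyl)phenoxy]-5-methoxybenzene, via bis(aryl formate) 13 (not isolated)
Conditions: mCPBA (3 equiv), CH2Cl2, 0 °C to rt, 6 h; then Et3N (cat.), MeOH, rt, 1 h
Reagents that add atoms: meta-chloroperoxybenzoic acid, OOC(=O)c1cccc(Cl)c1
Why: Two-fold Dakin-type Baeyer–Villiger oxidation in which the electron-rich para-aryloxy aryl group migrates in preference to hydride, and methanolysis of the resulting aryl formates unveils both arm phenols at once.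

Step 8
Reactants: 14 2-(4-chloro-3,5-dimethoxyphenoxy)-1,3-bis[4-hydroxy-2,6-dimethoxy-3-(2,4,6-trimethoxyphenyl)phenoxy]-5-methoxybenzene; 15 2-iodo-1,3,5-trimethoxybenzene (4 equiv)
Product: 16 2-(4-chloro-3,5-dimethoxyphenoxy)-1,3-bis[2,6-dimethoxy-4-(2,4,6-trimethoxyphenoxy)-3-(2,4,6-trimethoxyphenyl)phenoxy]-5-methoxybenzene
Conditions: CuI (40 mol%), picolinic acid (80 mol%), K3PO4 (4 equiv), DMSO, 100 °C, Ar, 36 h
Reagents that add atoms: none
Why: Two-fold Ullmann diaryl ether synthesis under the CuI/picolinic acid system developed for ortho-substituted phenols and aryl iodides, with the iodide reacting selectively over the ring E aryl chloride.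

Step 9
Reactants: 16 2-(4-chloro-3,5-dimethoxyphenoxy)-1,3-bis[2,6-dimethoxy-4-(2,4,6-trimethoxyphenoxy)-3-(2,4,6-trimethoxyphenyl)phenoxy]-5-methoxybenzene
Product: 17 CNP0275555.0, 4-(4-chloro-3,5-dihydroxyphenoxy)-3,5-bis[2,6-dihydroxy-4-(2,4,6-trihydroxyphenoxy)-3-(2,4,6-trihydroxyphenyl)phenoxy]phenol
Conditions: BBr3 (60 equiv, 1 M in CH2Cl2), CH2Cl2, −78 °C to rt, 24 h, Ar; then H2O, 0 °C; degassed reversed-phase HPLC
Reagents that add atoms: none
Why: Exhaustive Lewis-acid O-demethylation of all nineteen aryl methyl ethers (bromide attack on the boron-activated O–CH3), to which the diaryl ether, biaryl and aryl chloride bonds are inert.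

## Compound list

1 | syringaldehyde (4-hydroxy-3,5-dimethoxybenzaldehyde) | O=Cc1cc(OC)c(O)c(OC)c1 | starting material
2 | 2-bromo-4-hydroxy-3,5-dimethoxybenzaldehyde | O=Cc1cc(OC)c(O)c(OC)c1Br | intermediate
3 | (2,4,6-trimethoxyphenyl)boronic acid | COc1cc(OC)c(B(O)O)c(OC)c1 | starting material
4 | 4-hydroxy-3,5-dimethoxy-2-(2,4,6-trimethoxyphenyl)benzaldehyde | O=Cc1cc(OC)c(O)c(OC)c1-c1c(OC)cc(OC)cc1OC | intermediate
5 | 2,6-dichloro-1,4-benzoquinone | O=C1C=C(Cl)C(=O)C(Cl)=C1 | starting material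
6 | 2,6-bis[4-formyl-2,6-dimethoxy-3-(2,4,6-trimethoxyphenyl)phenoxy]-1,4-benzoquinone | O=C1C=C(Oc2c(OC)cc(C=O)c(-c3c(OC)cc(OC)cc3OC)c2OC)C(=O)C(Oc2c(OC)cc(C=O)c(-c3c(OC)cc(OC)cc3OC)c2OC)=C1 | intermediate
7 | 2,6-bis[4-formyl-2,6-dimethoxy-3-(2,4,6-trimethoxyphenyl)phenoxy]benzene-1,4-diol | Oc1cc(Oc2c(OC)cc(C=O)c(-c3c(OC)cc(OC)cc3OC)c2OC)c(O)c(Oc2c(OC)cc(C=O)c(-c3c(OC)cc(OC)cc3OC)c2OC)c1 | intermediate
8 | 2,6-bis[4-formyl-2,6-dimethoxy-3-(2,4,6-trimethoxyphenyl)phenoxy]-4-methoxyphenol | COc1cc(Oc2c(OC)cc(C=O)c(-c3c(OC)cc(OC)cc3OC)c2OC)c(O)c(Oc2c(OC)cc(C=O)c(-c3c(OC)cc(OC)cc3OC)c2OC)c1 | intermediate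
9 | 2-chloro-1,3-dimethoxybenzene | COc1cccc(OC)c1Cl | starting material
10 | 2-(4-chloro-3,5-dimethoxyphenyl)-4,4,5,5-tetramethyl-1,3,2-dioxaborolane | COc1cc(B2OC(C)(C)C(C)(C)O2)cc(OC)c1Cl | intermediate
11 | (4-chloro-3,5-dimethoxyphenyl)boronic acid | COc1cc(B(O)O)cc(OC)c1Cl | intermediate
12 | 2-(4-chloro-3,5-dimethoxyphenoxy)-1,3-bis[4-formyl-2,6-dimethoxy-3-(2,4,6-trimethoxyphenyl)phenoxy]-5-methoxybenzene | COc1cc(Oc2c(OC)cc(C=O)c(-c3c(OC)cc(OC)cc3OC)c2OC)c(Oc2cc(OC)c(Cl)c(OC)c2)c(Oc2c(OC)cc(C=O)c(-c3c(OC)cc(OC)cc3OC)c2OC)c1 | intermediate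
13 | 2-(4-chloro-3,5-dimethoxyphenoxy)-1,3-bis[4-(formyloxy)-2,6-dimethoxy-3-(2,4,6-trimethoxyphenyl)phenoxy]-5-methoxybenzene | COc1cc(Oc2c(OC)cc(OC=O)c(-c3c(OC)cc(OC)cc3OC)c2OC)c(Oc2cc(OC)c(Cl)c(OC)c2)c(Oc2c(OC)cc(OC=O)c(-c3c(OC)cc(OC)cc3OC)c2OC)c1 | intermediate
14 | 2-(4-chloro-3,5-dimethoxyphenoxy)-1,3-bis[4-hydroxy-2,6-dimethoxy-3-(2,4,6-trimethoxyphenyl)phenoxy]-5-methoxybenzene | COc1cc(Oc2c(OC)cc(O)c(-c3c(OC)cc(OC)cc3OC)c2OC)c(Oc2cc(OC)c(Cl)c(OC)c2)c(Oc2c(OC)cc(O)c(-c3c(OC)cc(OC)cc3OC)c2OC)c1 | intermediate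
15 | 2-iodo-1,3,5-trimethoxybenzene | COc1cc(OC)c(I)c(OC)c1 | starting material
16 | 2-(4-chloro-3,5-dimethoxyphenoxy)-1,3-bis[2,6-dimethoxy-4-(2,4,6-trimethoxyphenoxy)-3-(2,4,6-trimethoxyphenyl)phenoxy]-5-methoxybenzene | COc1cc(Oc2c(OC)cc(Oc4c(OC)cc(OC)cc4OC)c(-c3c(OC)cc(OC)cc3OC)c2OC)c(Oc2cc(OC)c(Cl)c(OC)c2)c(Oc2c(OC)cc(Oc4c(OC)cc(OC)cc4OC)c(-c3c(OC)cc(OC)cc3OC)c2OC)c1 | intermediate
17 | CNP0275555.0, 4-(4-chloro-3,5-dihydroxyphenoxy)-3,5-bis[2,6-dihydroxy-4-(2,4,6-trihydroxyphenoxy)-3-(2,4,6-trihydroxyphenyl)phenoxy]phenol (achiral) | Oc1cc(O)c(Oc2cc(O)c(Oc3cc(O)cc(Oc4c(O)cc(Oc5c(O)cc(O)cc5O)c(-c5c(O)cc(O)cc5O)c4O)c3Oc3cc(O)c(Cl)c(O)c3)c(O)c2-c2c(O)cc(O)cc2O)c(O)c1 | target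

## Step count and risk

Total step count: 9. Longest linear sequence: 8 steps (steps 1, 2, 3, 4, 6, 7, 8, 9 from syringaldehyde); step 5 is a one-step side branch.

**Step 3 (key double substitution on the quinone).** The risks are Michael addition of the phenoxide at the C–H positions of the quinone instead of chloride displacement, a sluggish second substitution, and base-induced quinone decomposition. The fallback replaces quinone chemistry with copper-mediated etherification of an aromatic ring C that already carries ring E. It sets out from 4 and 11 and comes back to the route at 12, so steps 3, 4 and 6 are bypassed. Commercial 2,6-dibromo-4-methoxyphenol is O-arylated with 11 under Chan–Lam conditions (Cu(OAc)2, pyridine, 4 Å MS, CH2Cl2, air, rt; precedented for 2,6-dihalophenols) to give 1,3-dibromo-2-(4-chloro-3,5-dimethoxyphenoxy)-5-methoxybenzene F1. A two-fold Ullmann coupling of this dibromide with 4 (2.5 equiv; CuI, picolinic acid, K3PO4, DMSO, 110 °C) then gives 12 directly.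

**Step 6 (Chan–Lam arylation of the phenol flanked by two bulky aryloxy groups).** The risk is that transmetalation and reductive elimination at divalent/trivalent copper are too slow at this hindered oxygen. The fallback uses metal-free ligand coupling on trivalent iodine instead. It sets out from 8 and 11 and comes back at 12. Boronic acid 11 is iododeboronated (NIS, MeCN, 80 °C) to 2-chloro-5-iodo-1,3-dimethoxybenzene F2. This iodide is oxidised and coupled in one pot (mCPBA, TsOH·H2O, MeCN, rt, then 1,3,5-trimethoxybenzene) to (4-chloro-3,5-dimethoxyphenyl)(2,4,6-trimethoxyphenyl)iodonium 4-methylbenzenesulfonate F3. The potassium phenoxide of 8 (K2CO3, toluene, 50 °C) then accepts the less electron-rich aryl group of the iodonium salt to give 12, while the trimethoxyphenyl group leaves as 2-iodo-1,3,5-trimethoxybenzene.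

**Step 8 (two-fold Ullmann with an electron-rich, di-ortho-substituted iodide onto ortho-aryl phenols).** The risk is low conversion at one or both sites. The fallback uses a formyl-activated electrophile and brings in the para-oxygen of rings A and F by a second Dakin oxidation instead of carrying it in. It sets out from 14 and comes back at 17. Bis-phenol 14 is coupled with commercial 4-bromo-3,5-dimethoxybenzaldehyde (3 equiv; CuI (10 mol%), picolinic acid, K3PO4, DMSO, 110 °C; the para-formyl group makes this bromide electron-poor and SNAr-competent) to give 2-(4-chloro-3,5-dimethoxyphenoxy)-1,3-bis[4-(4-formyl-2,6-dimethoxyphenoxy)-2,6-dimethoxy-3-(2,4,6-trimethoxyphenyl)phenoxy]-5-methoxybenzene F4. mCPBA (CH2Cl2, 0 °C) converts it into the bis-formate 2-(4-chloro-3,5-dimethoxyphenoxy)-1,3-bis[4-(4-(formyloxy)-2,6-dimethoxyphenoxy)-2,6-dimethoxy-3-(2,4,6-trimethoxyphenyl)phenoxy]-5-methoxybenzene F5. Methanolysis (Et3N, MeOH) gives 2-(4-chloro-3,5-dimethoxyphenoxy)-1,3-bis[4-(4-hydroxy-2,6-dimethoxyphenoxy)-2,6-dimethoxy-3-(2,4,6-trimethoxyphenyl)phenoxy]-5-methoxybenzene F6. BBr3 under the conditions of step 9 then cleaves its seventeen methyl ethers to give 17.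

## Further compounds

F1 | step 3 | 1,3-dibromo-2-(4-chloro-3,5-dimethoxyphenoxy)-5-methoxybenzene | COc1cc(Br)c(Oc2cc(OC)c(Cl)c(OC)c2)c(Br)c1
F2 | step 6 | 2-chloro-5-iodo-1,3-dimethoxybenzene | COc1cc(I)cc(OC)c1Cl
F3 | step 6 | (4-chloro-3,5-dimethoxyphenyl)(2,4,6-trimethoxyphenyl)iodonium 4-methylbenzenesulfonate | COc1cc([I+]c2c(OC)cc(OC)cc2OC)cc(OC)c1Cl.Cc1ccc(S(=O)(=O)[O-])cc1
F4 | step 8 | 2-(4-chloro-3,5-dimethoxyphenoxy)-1,3-bis[4-(4-formyl-2,6-dimethoxyphenoxy)-2,6-dimethoxy-3-(2,4,6-trimethoxyphenyl)phenoxy]-5-methoxybenzene | COc1cc(Oc2c(OC)cc(Oc4c(OC)cc(C=O)cc4OC)c(-c3c(OC)cc(OC)cc3OC)c2OC)c(Oc2cc(OC)c(Cl)c(OC)c2)c(Oc2c(OC)cc(Oc4c(OC)cc(C=O)cc4OC)c(-c3c(OC)cc(OC)cc3OC)c2OC)c1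
F5 | step 8 | 2-(4-chloro-3,5-dimethoxyphenoxy)-1,3-bis[4-(4-(formyloxy)-2,6-dimethoxyphenoxy)-2,6-dimethoxy-3-(2,4,6-trimethoxyphenyl)phenoxy]-5-methoxybenzene | COc1cc(Oc2c(OC)cc(Oc4c(OC)cc(OC=O)cc4OC)c(-c3c(OC)cc(OC)cc3OC)c2OC)c(Oc2cc(OC)c(Cl)c(OC)c2)c(Oc2c(OC)cc(Oc4c(OC)cc(OC=O)cc4OC)c(-c3c(OC)cc(OC)cc3OC)c2OC)c1
F6 | step 8 | 2-(4-chloro-3,5-dimethoxyphenoxy)-1,3-bis[4-(4-hydroxy-2,6-dimethoxyphenoxy)-2,6-dimethoxy-3-(2,4,6-trimethoxyphenyl)phenoxy]-5-methoxybenzene | COc1cc(Oc2c(OC)cc(Oc4c(OC)cc(O)cc4OC)c(-c3c(OC)cc(OC)cc3OC)c2OC)c(Oc2cc(OC)c(Cl)c(OC)c2)c(Oc2c(OC)cc(Oc4c(OC)cc(O)cc4OC)c(-c3c(OC)cc(OC)cc3OC)c2OC)c1
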